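1. Retrosynthetic cuts, in order: the epoxide oxygen on C4–C5, the C8–O acyl bond and C11=C13. The C6–O–C12 lactone is then exchanged for a C6–O–C15 butenolide, C1–C4 and C5–C10 are re-joined (reverse of the key step), and C4–C5 and C1–C10 are cut as an enone–cyclobutene (2+2) photocycloaddition.
2. Enabling feature (germacrane numbering): ring C1–C10 holds a cis C1=C10 olefin (methyl C14 on C10) and, hidden in the epoxide, a trans C4=C5 olefin. This cis,trans-cyclodeca-1,5-diene is what a bicyclo[2.2.0]hexane (C1, C2, C3, C4, C5, C10) fused to a cyclohexane (C5–C10) gives on heating, and C15 on C4 and the oxygen on C6 lie cis across C4=C5, so they can be tied as a five-membered lactone.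
3. Forward order of rings: cyclohexane C5–C10 (from (R)-3-methylcyclohexanone), both four-membered rings in one photocycloaddition, the C6–O–C15 lactone tether, the ten-membered ring by thermal scission, the 6,12-lactone, the epoxide.
4. Stereochemistry: the methyl centre of the starting ketone (C10) sets C8 (Luche reduction). O8 then sets C7 (anti hydroboration) and C6 (hydroxyl-directed hydride), and C10 is erased afterwards. C4 and C5 come from hydroxyl-directed epoxidation on the outer face of the trans olefin.

Key step: step 15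

Remark on notation: germacrane numbering is used for all ring atoms from compound 1 on. β is the face of C11 on C7 (H-7 is α). "Ring-trans" and "ring-cis" describe the two ring bonds at an olefin of the ten-membered ring.
Assumption: any trans-fused junction formed in the photocycloaddition equilibrates at C5 to the cis-fused ketone on neutral alumina.

Step 1
Reactants: 1 (R)-3-methylcyclohexan-1-one
Product: 3 (R)-5-methylcyclohex-2-en-1-one, via trimethylsilyl enol ether 2 (not isolated)
Conditions: LiN(i-Pr)2, THF, −78 °C; Me3SiCl; then Pd(OAc)2 (10 mol %), O2, DMSO, rt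
Reagents that add atoms: chlorotrimethylsilane, C[Si](C)(C)Cl (silyl group held by 2 only)
Why: Kinetic deprotonation at the methylene remote from the methyl-bearing carbon followed by Saegusa–Ito dehydrogenation should give the enone with the methyl centre (future C10) untouched, the achiral 3-methyl isomer from the minor enolate being removed by chromatography.

Step 2
Reactants: 3 (R)-5-methylcyclohex-2-en-1-one
Product: 4 (R)-2-iodo-5-methylcyclohex-2-en-1-one
Conditions: I2, K2CO3, DMAP (cat.), THF–H2O, rt
Reagents that add atoms: iodine, II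
Why: Baylis–Hillman-type α-iodination of an enone (amine conjugate addition, iodination of the enolate, elimination) places the halogen on the future C7.

Step 3
Reactants: 4 (R)-2-iodo-5-methylcyclohex-2-en-1-one
Product: 5 (1R,5R)-2-iodo-5-methylcyclohex-2-en-1-ol (hydroxyl cis to methyl)
Conditions: NaBH4, CeCl3·7H2O, MeOH, −78 → 0 °C
Reagents that add atoms: none
Why: Luche 1,2-reduction by axial hydride attack on the half-chair with a pseudo-equatorial methyl should give the pseudo-equatorial alcohol cis to the methyl, which sets C8 (8β) from C10.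

Step 4
Reactants: 5 (1R,5R)-2-iodo-5-methylcyclohex-2-en-1-ol
Product: 6 (1R,5R)-1-(tert-butyldimethylsilyloxy)-2-iodo-5-methylcyclohex-2-ene
Conditions: t-BuMe2SiCl, imidazole, DMF, rt
Reagents that add atoms: tert-butyldimethylsilyl chloride, CC(C)(C)[Si](C)(C)Cl
Why: Standard silylation masks O8 for the organozinc coupling and keeps it distinct from the C6 oxygen introduced in step 6.

Step 5
Reactants: 6 (1R,5R)-1-(tert-butyldimethylsilyloxy)-2-iodo-5-methylcyclohex-2-ene; 7 tert-butyl bromoacetate
Product: 9 tert-butyl 2-[(4R,6R)-6-(tert-butyldimethylsilyloxy)-4-methylcyclohex-1-en-1-yl]acetate, via Reformatsky zinc reagent 8 (not isolated)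
Conditions: Zn, Me3SiCl (cat.), THF, 40 °C; then 6, Pd2(dba)3, XPhos, THF, 50 °C
Reagents that add atoms: zinc, [Zn] (held by 8 only)
Why: Negishi-type coupling of a Reformatsky reagent with an alkenyl iodide (oxidative addition to zerovalent palladium, transmetalation, reductive elimination) forms C7–C11 with the olefin fixed at C6=C7.

Step 6
Reactants: 9 tert-butyl 2-[(4R,6R)-6-(tert-butyldimethylsilyloxy)-4-methylcyclohex-1-en-1-yl]acetate
Product: 11 cyclohexane C5–C10 bearing 6α-OH; 7β-CH2CO2t-Bu; 8β-OSiMe2t-Bu; 10β-CH3, via C6 alkylborane 10 (not isolated)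
Conditions: BH3·THF, THF, 0 °C; then H2O2, aq NaOH, 0 °C
Reagents that add atoms: borane–THF, B (boron held by 10 only); hydrogen peroxide, OO
Why: Hydroboration–oxidation places boron on the less substituted C6 and adds H and B syn on the α face, anti to the allylic silyl ether and the methyl group, so that C11 ends cis to O8 and C7 is set, the tert-butyl ester being inert to borane at this temperature.

Step 7
Reactants: 11 6α-alcohol
Product: 12 cyclohexan-6-one bearing 7β-CH2CO2t-Bu; 8β-OSiMe2t-Bu; 10β-CH3
Conditions: Dess–Martin periodinane, CH2Cl2, 0 °C → rt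
Reagents that add atoms: none
Why: Periodinane oxidation is close to neutral, so the axial C7 side chain should not epimerise and the β-silyloxy group should not be eliminated.

Step 8
Reactants: 12 6-ketone
Product: 14 tert-butyl 2-[(1R,6R)-6-(tert-butyldimethylsilyloxy)-4-methyl-2-oxocyclohex-3-en-1-yl]acetate, via kinetic silyl enol ether 13 (not isolated)
Conditions: LiN(i-Pr)2, Me3SiCl, THF, −78 °C; then Pd(OAc)2 (10 mol %), O2, DMSO, rt
Reagents that add atoms: chlorotrimethylsilane, C[Si](C)(C)Cl (silyl group held by 13 only)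
Why: Kinetic enolisation toward the unhindered C5 methylene and Saegusa–Ito dehydrogenation create the C5=C10 enone under neutral conditions, erase the relay centre C10 and avoid the base that would expel the silanol and aromatise the ring.

Step 9
Reactants: 15 ethyl 1-bromocyclobutane-1-carboxylate
Product: 16 cyclobut-1-ene-1-carboxylic acid
Conditions: KOH, toluene, reflux; then aq HCl, 0 °C
Reagents that add atoms: potassium hydroxide, [K+].[OH-]
Why: E2 dehydrobromination and saponification in one operation is the established entry to this cyclobutene acid.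

Step 10
Reactants: 16 cyclobut-1-ene-1-carboxylic acid
Product: 17 methyl cyclobut-1-ene-1-carboxylate
Conditions: MeI, K2CO3, DMF, 0 °C → rt
Reagents that add atoms: iodomethane, CI
Why: O-alkylation of the carboxylate avoids acid and heat, under which the strained acrylate would polymerise.

Step 11
Reactants: 14 enone; 17 methyl cyclobut-1-ene-1-carboxylate
Product: 18 head-to-head cis-anti-cis tricyclo[4.4.0.0(2,5)]decanone: C4(CO2Me)–C5 and C1–C10 bonds on the α face; H-5 and C14 β; 6-oxo; 7β-CH2CO2t-Bu; 8β-OSiMe2t-Bu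
Conditions: hν (medium-pressure Hg lamp, Pyrex), 17 (5 equiv), CH2Cl2, −20 °C; then neutral Al2O3, CH2Cl2
Reagents that add atoms: none
Why: In this triplet-enone (2+2) photocycloaddition the electron-poor cyclobutene should add head-to-head (C4 to C5, C1 to C10) and exo (cis-anti-cis) on the α face, opposite to the β substituents on C7 and C8, and the four new centres serve only to place C15 next to C6 before they are erased in step 15.

Step 12
Reactants: 18 photoadduct
Product: 19 8β-hydroxy ketone of the photoadduct
Conditions: HF·pyridine, THF, 0 °C → rt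
Reagents that add atoms: none
Why: Acidic fluoride frees O8 as the directing group for step 13 without the base that would cause retro-aldol cleavage or epimerisation at C7.

Step 13
Reactants: 19 8β-hydroxy ketone
Product: 21 tetracyclic C6–O–C15 γ-lactone with free 8β-OH and 7β-CH2CO2t-Bu, via anti-diol ester 20 (not isolated)
Conditions: Me4NBH(OAc)3, MeCN–AcOH, −25 °C; then PPTS (cat.), toluene, 50 °C
Reagents that add atoms: none
Why: In the Evans–Saksena reduction boron binds the β hydroxyl on C8 and passes hydride within the complex to the β face of C6, giving the 1,3-anti 6α alcohol, which sits next to C15 on the α face and closes the γ-lactone with loss of methanol, an outcome open only to the α-face photoadduct.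

Step 14
Reactants: 21 hydroxy lactone
Product: 22 tetracyclic C6–O–C15 γ-lactone with 8β-OSiMe2t-Bu and 7β-CH2CO2t-Bu
Conditions: t-BuMe2SiOTf, 2,6-lutidine, CH2Cl2, −40 → 0 °C
Reagents that add atoms: tert-butyldimethylsilyl triflate, CC(C)(C)[Si](C)(C)OS(=O)(=O)C(F)(F)F
Why: The silyl triflate covers the hindered C8 hydroxyl so that it cannot compete with O6 for C12 when the 6,12-lactone is closed in step 18.

Step 15
Reactants: 22 tetracyclic lactone
Product: 23 ten-membered (ring-cis C1=C10, ring-trans C4=C5) diene bridged by the C6–O–C15 butenolide; 7β-CH2CO2t-Bu; 8β-OSiMe2t-Bu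
Conditions: toluene (degassed, dilute), BHT, silylated sealed tube, 140 °C
Reagents that add atoms: none
Why: Homolysis of the strained central C1–C4 bond, eased by the lactone carbonyl C15 on C4, gives a cyclohexane-1,4-diyl (C1, C2, C3, C4, C5, C10) that relaxes to a chair and cleaves the aligned, most substituted C5–C10 bond, forming C1=C10 and C4=C5. The closest known reaction type is the thermal cycloreversion of enone–cyclobutene photoadducts (bicyclo[2.2.0]hexanes) to cis,trans-cyclodeca-1,5-dienes. The ten-membered ring is not closed by bond formation but is unveiled by loss of the two bonds shared by the six-membered and the four-membered rings, so no macrocyclisation is needed. No stereocentre is created, C1, C4, C5 and C10 are erased, and C6, C7 and C8 are untouched. The step needs ring-trans C4=C5 together with ring-cis C1=C10, and this is secured because the five-membered lactone can only hold C15 and C6 cis on C4=C5 (C3 and C6 anti), which fixes C6 equatorial and C9 axial on the chair diyl and so delivers the cis C1=C10 olefin. Scission of C5–C10 instead of C2–C3 is favoured by its higher substitution, and the temperature is kept at the minimum for opening so that Cope rearrangement to the divinylcyclohexane stays slow.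

Step 16
Reactants: 23 butenolide-bridged diene
Product: 25 6α,15-diol of the cyclodecadiene with 7β-CH2CO2t-Bu and 8β-OSiMe2t-Bu, via lactol 24 (not isolated)
Conditions: i-Bu2AlH (1.2 equiv), CH2Cl2, −78 °C; MeOH; then NaBH4, CeCl3·7H2O, MeOH, −40 → 0 °C
Reagents that add atoms: none
Why: Lactone-to-lactol reduction at low temperature spares the hindered tert-butyl ester, and borohydride under Luche conditions then reduces the ring-opened hydroxy enal 1,2 before it can dehydrate to a furan.

Step 17
Reactants: 25 diol
Product: 26 15-O-tert-butyldiphenylsilyl ether with free 6α-OH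
Conditions: t-BuPh2SiCl, imidazole, CH2Cl2, 0 °C
Reagents that add atoms: tert-butyldiphenylsilyl chloride, CC(C)(C)[Si](Cl)(c1ccccc1)c1ccccc1
Why: The bulky chlorosilane selects the primary allylic hydroxyl over the secondary one at C6.

Step 18
Reactants: 26 silyl ether
Product: 29 trans-fused 6α,12-lactone with 8β-OSiMe2t-Bu and 15-OSiPh2t-Bu, via bis(trimethylsilyl) derivative 27 (not isolated), via hydroxy acid 28 (not isolated)
Conditions: Me3SiOTf, 2,6-lutidine, CH2Cl2, 0 °C; then aq citric acid, THF, rt
Reagents that add atoms: trimethylsilyl triflate, C[Si](C)(C)OS(=O)(=O)C(F)(F)F (silyl groups held by 27 only)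
Why: Silyl triflate–lutidine cleavage of the tert-butyl ester avoids strong protic acid on the allylic ethers and the 1,5-diene, and the γ-hydroxy acid freed on mild hydrolysis should close to the 6,12-lactone because O6 is the only free hydroxyl.

Step 19
Reactants: 29 6,12-lactone
Product: 32 α-methylene-γ-lactone (C11=C13) with 8β-OSiMe2t-Bu and 15-OSiPh2t-Bu, via Mannich base 30 (not isolated), via methiodide 31 (not isolated)
Conditions: LiN(i-Pr)2, THF, −78 °C; [Me2N=CH2]I, −78 °C → rt; then MeI, MeOH, rt; then aq NaHCO3, CH2Cl2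
Reagents that add atoms: dimethylmethyleneammonium iodide, C[N+](C)=C.[I-]; iodomethane, CI (methyl held by 31 only)
Why: Mannich reaction of the lactone enolate followed by quaternisation and Hofmann-type elimination is the standard α-methylenation of γ-lactones, and C11 becomes trigonal so its transient configuration does not matter.

Step 20
Reactants: 32 α-methylene lactone
Product: 33 8β-alcohol with 15-OSiPh2t-Bu
Conditions: HF·pyridine, pyridine, THF, 0 °C → rt
Reagents that add atoms: none
Why: Under acidic fluoride the tert-butyldimethylsilyl ether is cleaved faster than the tert-butyldiphenylsilyl ether, so only O8 is freed.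

Step 21
Reactants: 34 (tert-butyldimethylsilyloxy)acetaldehyde; 35 ethyl 2-(triphenylphosphoranylidene)propanoate
Product: 36 ethyl (E)-4-(tert-butyldimethylsilyloxy)-2-methylbut-2-enoate
Conditions: CH2Cl2, rt
Reagents that add atoms: none
Why: The Wittig reaction of a stabilised α-methyl ylide with an aldehyde gives the (E)-trisubstituted enoate.

Step 22
Reactants: 36 ethyl ester
Product: 37 (E)-4-(tert-butyldimethylsilyloxy)-2-methylbut-2-enoic acid
Conditions: LiOH, THF–MeOH–H2O, rt; then aq HCl to pH 4, 0 °C
Reagents that add atoms: lithium hydroxide, [Li+].[OH-]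
Why: Saponification leaves the silyl ether and the olefin geometry intact when the acidification is kept mild.

Step 23
Reactants: 33 8β-alcohol; 37 silyloxy tiglic acid
Product: 38 8β-[(E)-4-(tert-butyldimethylsilyloxy)-2-methylbut-2-enoyloxy] lactone with 15-OSiPh2t-Bu
Conditions: DCC, DMAP, CH2Cl2, 0 °C → rt
Reagents that add atoms: none
Why: Steglich esterification acylates the only free hydroxyl with retention at C8 and without isomerising the (E)-enoate.

Step 24
Reactants: 38 bis-silyl ether
Product: 39 15,4′-diol (4,5-deoxy precursor of the target)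
Conditions: Bu4NF, AcOH, THF, 0 °C → rt
Reagents that add atoms: none
Why: Buffered fluoride removes both silyl ethers without base-induced addition to the methylene lactone or acyl migration.

Step 25
Reactants: 39 diol
Product: 40 CNP0187639.2
Conditions: VO(acac)2 (cat.), t-BuOOH, CH2Cl2, 0 °C
Reagents that add atoms: tert-butyl hydroperoxide, CC(C)(C)OO
Why: In the vanadium-catalysed hydroxyl-directed epoxidation the C15 hydroxyl carries the peroxide to C4=C5 only (C1=C10 has no allylic hydroxyl, the enoate and methylene lactone olefins are electron-poor), and because allylic strain keeps H-6 in the olefin plane while the ring chain covers the inner face, oxygen arrives on the outer face that also bears O6, giving the 4S,5R epoxide.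

Compound list
1 | (R)-3-methylcyclohexan-1-one | C[C@@H]1CCCC(=O)C1 | starting material
2 | trimethylsilyl enol ether of 1 (C7=C8) | C[C@@H]1CCC=C(O[Si](C)(C)C)C1 | intermediate
3 | (R)-5-methylcyclohex-2-en-1-one | C[C@@H]1CC=CC(=O)C1 | intermediate
4 | (R)-2-iodo-5-methylcyclohex-2-en-1-one | C[C@@H]1CC=C(I)C(=O)C1 | intermediate
5 | (1R,5R)-2-iodo-5-methylcyclohex-2-en-1-ol | C[C@@H]1CC=C(I)[C@H](O)C1 | intermediate
6 | (1R,5R)-1-(tert-butyldimethylsilyloxy)-2-iodo-5-methylcyclohex-2-ene | C[C@@H]1CC=C(I)[C@H](O[Si](C)(C)C(C)(C)C)C1 | intermediate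
7 | tert-butyl bromoacetate | CC(C)(C)OC(=O)CBr | starting material
8 | (2-tert-butoxy-2-oxoethyl)zinc bromide | CC(C)(C)OC(=O)C[Zn]Br | intermediate
9 | tert-butyl 2-[(4R,6R)-6-(tert-butyldimethylsilyloxy)-4-methylcyclohex-1-en-1-yl]acetate | C[C@@H]1CC=C(CC(=O)OC(C)(C)C)[C@H](O[Si](C)(C)C(C)(C)C)C1 | intermediate
10 | 6α-boryl cyclohexane (7β side chain, 8β silyl ether, 10β methyl) | C[C@@H]1C[C@@H](B)[C@H](CC(=O)OC(C)(C)C)[C@H](O[Si](C)(C)C(C)(C)C)C1 | intermediate
11 | 6α-hydroxy cyclohexane (7β side chain, 8β silyl ether, 10β methyl) | C[C@@H]1C[C@@H](O)[C@H](CC(=O)OC(C)(C)C)[C@H](O[Si](C)(C)C(C)(C)C)C1 | intermediate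
12 | 6-oxo cyclohexane (7β side chain, 8β silyl ether, 10β methyl) | C[C@@H]1CC(=O)[C@H](CC(=O)OC(C)(C)C)[C@H](O[Si](C)(C)C(C)(C)C)C1 | intermediate
13 | C5=C6 trimethylsilyl enol ether of 12 | C[C@@H]1C=C(O[Si](C)(C)C)[C@H](CC(=O)OC(C)(C)C)[C@H](O[Si](C)(C)C(C)(C)C)C1 | intermediate
14 | tert-butyl 2-[(1R,6R)-6-(tert-butyldimethylsilyloxy)-4-methyl-2-oxocyclohex-3-en-1-yl]acetate | CC1=CC(=O)[C@H](CC(=O)OC(C)(C)C)[C@H](O[Si](C)(C)C(C)(C)C)C1 | intermediate
15 | ethyl 1-bromocyclobutane-1-carboxylate | CCOC(=O)C1(Br)CCC1 | starting material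
16 | cyclobut-1-ene-1-carboxylic acid | OC(=O)C1=CCC1 | intermediate
17 | methyl cyclobut-1-ene-1-carboxylate | COC(=O)C1=CCC1 | intermediate
18 | head-to-head cis-anti-cis photoadduct (6-oxo, C15 methyl ester, 8β silyl ether) | O=C1[C@@H]2[C@@]3(C(=O)OC)CC[C@H]3[C@]2(C)C[C@@H](O[Si](C)(C)C(C)(C)C)[C@H]1CC(=O)OC(C)(C)C | intermediate
19 | 8β-hydroxy ketone of the photoadduct | O=C1[C@@H]2[C@@]3(C(=O)OC)CC[C@H]3[C@]2(C)C[C@@H](O)[C@H]1CC(=O)OC(C)(C)C | intermediate
20 | 6α,8β-diol methyl ester | O[C@@H]1[C@@H]2[C@@]3(C(=O)OC)CC[C@H]3[C@]2(C)C[C@@H](O)[C@H]1CC(=O)OC(C)(C)C | intermediate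
21 | tetracyclic C6–O–C15 lactone, 8β-OH | O1[C@@H]2[C@@H]3[C@@]4(C1=O)CC[C@H]4[C@]3(C)C[C@@H](O)[C@H]2CC(=O)OC(C)(C)C | intermediate
22 | tetracyclic C6–O–C15 lactone, 8β silyl ether (key-step precursor) | O1[C@@H]2[C@@H]3[C@@]4(C1=O)CC[C@H]4[C@]3(C)C[C@@H](O[Si](C)(C)C(C)(C)C)[C@H]2CC(=O)OC(C)(C)C | intermediate
23 | butenolide-bridged cis,trans-cyclodeca-1(10),4-diene (key-step product) | O=C1O[C@@H]2/C=C1/CC/C=C(C)\C[C@@H](O[Si](C)(C)C(C)(C)C)[C@H]2CC(=O)OC(C)(C)C | intermediate
24 | C15 lactol of 23 | OC1O[C@@H]2/C=C1/CC/C=C(C)\C[C@@H](O[Si](C)(C)C(C)(C)C)[C@H]2CC(=O)OC(C)(C)C | intermediate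
25 | 6α,15-diol tert-butyl ester | O[C@@H]1/C=C(CO)/CC/C=C(C)\C[C@@H](O[Si](C)(C)C(C)(C)C)[C@H]1CC(=O)OC(C)(C)C | intermediate
26 | 15-O-tert-butyldiphenylsilyl ether of 25 | O[C@@H]1/C=C(CO[Si](c2ccccc2)(c2ccccc2)C(C)(C)C)/CC/C=C(C)\C[C@@H](O[Si](C)(C)C(C)(C)C)[C@H]1CC(=O)OC(C)(C)C | intermediate
27 | 6-O-trimethylsilyl ether trimethylsilyl ester | C[Si](C)(C)O[C@@H]1/C=C(CO[Si](c2ccccc2)(c2ccccc2)C(C)(C)C)/CC/C=C(C)\C[C@@H](O[Si](C)(C)C(C)(C)C)[C@H]1CC(=O)O[Si](C)(C)C | intermediate
28 | 6α-hydroxy C12 acid | O[C@@H]1/C=C(CO[Si](c2ccccc2)(c2ccccc2)C(C)(C)C)/CC/C=C(C)\C[C@@H](O[Si](C)(C)C(C)(C)C)[C@H]1CC(=O)O | intermediate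
29 | trans-fused 6α,12-lactone | C1C(=O)O[C@H]2[C@H]1[C@H](O[Si](C)(C)C(C)(C)C)C/C(C)=C\CC/C(CO[Si](c3ccccc3)(c3ccccc3)C(C)(C)C)=C/2 | intermediate
30 | 11-(dimethylaminomethyl) lactone | CN(C)CC1C(=O)O[C@H]2[C@H]1[C@H](O[Si](C)(C)C(C)(C)C)C/C(C)=C\CC/C(CO[Si](c3ccccc3)(c3ccccc3)C(C)(C)C)=C/2 | intermediate
31 | trimethylammonium iodide of 30 | C[N+](C)(C)CC1C(=O)O[C@H]2[C@H]1[C@H](O[Si](C)(C)C(C)(C)C)C/C(C)=C\CC/C(CO[Si](c3ccccc3)(c3ccccc3)C(C)(C)C)=C/2.[I-] | intermediate
32 | α-methylene lactone, 8β silyl ether | C=C1C(=O)O[C@H]2[C@H]1[C@H](O[Si](C)(C)C(C)(C)C)C/C(C)=C\CC/C(CO[Si](c3ccccc3)(c3ccccc3)C(C)(C)C)=C/2 | intermediate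
33 | α-methylene lactone, 8β-OH | C=C1C(=O)O[C@H]2[C@H]1[C@H](O)C/C(C)=C\CC/C(CO[Si](c3ccccc3)(c3ccccc3)C(C)(C)C)=C/2 | intermediate
34 | (tert-butyldimethylsilyloxy)acetaldehyde | O=CCO[Si](C)(C)C(C)(C)C | starting material
35 | ethyl 2-(triphenylphosphoranylidene)propanoate | CCOC(=O)C(C)=P(c1ccccc1)(c1ccccc1)c1ccccc1 | starting material
36 | ethyl (E)-4-(tert-butyldimethylsilyloxy)-2-methylbut-2-enoate | CCOC(=O)/C(C)=C/CO[Si](C)(C)C(C)(C)C | intermediate
37 | (E)-4-(tert-butyldimethylsilyloxy)-2-methylbut-2-enoic acid | OC(=O)/C(C)=C/CO[Si](C)(C)C(C)(C)C | intermediate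
38 | 8β-ester, bis-silyl ether | C=C1C(=O)O[C@H]2[C@H]1[C@H](OC(=O)/C(C)=C/CO[Si](C)(C)C(C)(C)C)C/C(C)=C\CC/C(CO[Si](c3ccccc3)(c3ccccc3)C(C)(C)C)=C/2 | intermediate
39 | 8β-ester, 15,4′-diol | C=C1C(=O)O[C@H]2[C@H]1[C@H](OC(=O)/C(C)=C/CO)C/C(C)=C\CC/C(CO)=C/2 | intermediate
40 | CNP0187639.2 | C=C1C(=O)O[C@H]2[C@H]1[C@H](OC(=O)/C(C)=C/CO)C/C(C)=C\CC[C@@]1(CO)O[C@H]21 | target

Total step count: 25. Longest linear sequence: 21 (steps 1–8, 11–20, 23–25).

Steps most likely to fail

Step 15. The diene may drift on by Cope rearrangement to the divinylcyclohexane, or the diyl may cleave C2–C3, because ring opening and rearrangement need similar temperatures.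
- The fallback opens the cage one oxidation level higher and sets out from 18.
- Heating 18 in toluene should give the cyclodeca-1(10),4-dien-6-one keto ester F1. There C4=C5 is conjugated with both C6=O and C15, a stabilisation that rearrangement would partly give up.
- The ring-trans geometry at C4=C5 then rests on the chair diyl that keeps C6 and C14 equatorial.
- HF·pyridine frees the β-hydroxy dienone F2.
- Me4NBH(OAc)3 delivers hydride from O8 to give the anti-diol ester F3, which lactonises to the 8β-hydroxy butenolide F4.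
- t-BuMe2SiOTf with 2,6-lutidine returns to the route at 23.

Step 16. The tert-butyl ester may be over-reduced, or the lactol may dehydrate to a bridged furan.
- The fallback drops the chemoselective reduction and sets out from 23.
- LiAlH4 in THF reduces both carboxyl groups to the 6,12,15-triol F5.
- TEMPO with PhI(OAc)2 oxidises both primary alcohols. The saturated C12 aldehyde is captured by O6 as a lactol and carried on to the lactone, while C15 stops as the conjugated aldehyde, giving the 6,12-lactone enal F6.
- Luche reduction touches only the enal and gives the 15-hydroxy lactone F7.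
- t-BuPh2SiCl with imidazole comes back to the route at 29.

Step 25. Facial or site selectivity may be poor, or the new epoxide may be opened across the ring at the Lewis-acidic vanadium centre.
- The fallback replaces control by ring conformation with control by the catalyst.
- Setting out from 39, a Sharpless epoxidation is used: Ti(OiPr)4, L-(+)-diethyl tartrate, t-BuOOH, 4 Å sieves, CH2Cl2, −20 °C.
- This tartrate delivers oxygen to the face that makes the hydroxymethyl-bearing carbon C4 (S), the same outer face, so substrate and catalyst are matched.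
- The electron-poor side-chain olefin reacts far more slowly.
- The fallback arrives directly at 40 and makes no new compound (F0).

Step 11 is next in line. A wrong-face adduct formed there is sorted out in step 13, because only the α-face adduct can lactonise.

Further compounds
F1 | step 15 | cyclodeca-1(10),4-dien-6-one with C15 methyl ester and 8β silyl ether | O=C1/C=C(C(=O)OC)/CC/C=C(C)\C[C@@H](O[Si](C)(C)C(C)(C)C)[C@H]1CC(=O)OC(C)(C)C
F2 | step 15 | 8β-hydroxy cyclodecadienone | O=C1/C=C(C(=O)OC)/CC/C=C(C)\C[C@@H](O)[C@H]1CC(=O)OC(C)(C)C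
F3 | step 15 | 6α,8β-diol methyl ester of the cyclodecadiene | O[C@@H]1/C=C(C(=O)OC)/CC/C=C(C)\C[C@@H](O)[C@H]1CC(=O)OC(C)(C)C
F4 | step 15 | 8β-hydroxy butenolide-bridged cyclodecadiene | O=C1O[C@@H]2/C=C1/CC/C=C(C)\C[C@@H](O)[C@H]2CC(=O)OC(C)(C)C
F5 | step 16 | 6,12,15-triol with 8β silyl ether | O[C@@H]1/C=C(CO)/CC/C=C(C)\C[C@@H](O[Si](C)(C)C(C)(C)C)[C@H]1CCO
F6 | step 16 | 6α,12-lactone 15-al | C1C(=O)O[C@H]2[C@H]1[C@H](O[Si](C)(C)C(C)(C)C)C/C(C)=C\CC/C(C=O)=C/2
F7 | step 16 | 6α,12-lactone 15-ol | C1C(=O)O[C@H]2[C@H]1[C@H](O[Si](C)(C)C(C)(C)C)C/C(C)=C\CC/C(CO)=C/2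
F0 | step 25 | none | none
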